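Numbering: chain C1–C12 from the ethyl end, C13 the carboxyl carbon on C5, ring O1', C2'–C6'. Everything rests on forming C9–CH3 and C7–C8 in one operation. The feature exploited is the isolated C9 methyl stereocentre, one methylene (C8) from the E-C6=C7 alkene and remote from the C3–C5 triad and the dihydropyranone ring. Zirconium-catalysed asymmetric methylalumination of a terminal alkene creates C9, and the alkylmetal is cross-coupled in the same flask with an E-alkenyl iodide. The precursors are the silyl ether of pent-4-en-1-ol (C8–C12) and an acetonide-protected iodide (C1–C7, C13) already holding C3, C4 and C5. The acylpyranone and the C13 carboxyl follow.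

Key step: step 9

Remark: the acylpyranone is written throughout as the 4-hydroxy enol tautomer shown in the target; compound 23 is the enol form of (6R)-6-methyloxane-2,4-dione.

Step 1
Reactants: 1 (S)-2-methylbutan-1-ol
Product: 3 ethyl (2E,4S)-4-methylhex-2-enoate, via (S)-2-methylbutanal 2 (not isolated)
Conditions: TEMPO (cat.), PhI(OAc)2, CH2Cl2, rt; then Ph3P=CHCO2Et, rt, one pot
Reagents that add atoms: ethyl (triphenylphosphoranylidene)acetate, CCOC(=O)C=P(c1ccccc1)(c1ccccc1)c1ccccc1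
Why: Nitroxyl-catalysed alcohol oxidation followed in the same flask by Wittig olefination with a stabilised ylide should give the E-enoate, and trapping the volatile aldehyde 2 under non-basic conditions keeps the C3 centre (S) of 1 intact.

Step 2
Reactants: 3 ethyl (2E,4S)-4-methylhex-2-enoate
Product: 4 (2E,4S)-4-methylhex-2-en-1-ol
Conditions: iBu2AlH (2.2 equiv), CH2Cl2, −78 to 0 °C; aqueous potassium sodium tartrate
Reagents that add atoms: none
Why: 1,2-Reduction of an α,β-unsaturated ester with an aluminium hydride gives the allylic alcohol without change at the alkene or at C3.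

Step 3
Reactants: 4 (2E,4S)-4-methylhex-2-en-1-ol
Product: 5 [(2R,3R)-3-[(2S)-butan-2-yl]oxiran-2-yl]methanol
Conditions: Ti(OiPr)4 (cat.), D-(−)-diisopropyl tartrate (cat.), tBuOOH, 4 Å molecular sieves, CH2Cl2, −20 °C
Reagents that add atoms: tert-butyl hydroperoxide, CC(C)(C)OO
Why: Sharpless asymmetric epoxidation of the E-allylic alcohol: the titanium–D-(−)-tartrate catalyst delivers oxygen to one alkene face under reagent control and should give the (2R,3R)-epoxide, which sets the future C4 (its C–O bond is kept) and prepares the inversion that will set C5.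

Step 4
Reactants: 5 [(2R,3R)-3-[(2S)-butan-2-yl]oxiran-2-yl]methanol
Product: 6 (2S,3R,4S)-2-ethenyl-4-methylhexane-1,3-diol
Conditions: CH2=CHMgBr (4 equiv), CuI (15 mol%), THF/Et2O, −30 to 0 °C; aqueous NH4Cl; aqueous NaIO4 treatment of the crude product to cleave any 1,2-diol regioisomer
Reagents that add atoms: vinylmagnesium bromide, C=C[Mg]Br
Why: Copper-catalysed SN2 opening of a 2,3-epoxy alcohol by a vinyl Grignard reagent: attack at the epoxide carbon next to CH2OH, the one not shielded by the sec-butyl group, with inversion turns the trans-epoxide into the anti 2-vinyl-1,3-diol and so sets C5.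

Step 5
Reactants: 6 (2S,3R,4S)-2-ethenyl-4-methylhexane-1,3-diol
Product: 7 (4R,5S)-4-[(2S)-butan-2-yl]-5-ethenyl-2,2-dimethyl-1,3-dioxane
Conditions: Me2C(OMe)2, pyridinium p-toluenesulfonate (cat.), CH2Cl2, rt
Reagents that add atoms: 2,2-dimethoxypropane, COC(C)(C)OC
Why: Acid-catalysed transacetalisation of a 1,3-diol gives the six-membered acetonide, whose trans (diequatorial) arrangement follows from the anti diol and locks C4 and C5 for the steps ahead.

Step 6
Reactants: 7 (4R,5S)-4-[(2S)-butan-2-yl]-5-ethenyl-2,2-dimethyl-1,3-dioxane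
Product: 9 (4R,5S)-4-[(2S)-butan-2-yl]-2,2-dimethyl-1,3-dioxane-5-carbaldehyde, via ozonide 8 (not isolated)
Conditions: O3, CH2Cl2, −78 °C; then PPh3, −78 °C to rt
Reagents that add atoms: ozone, [O-][O+]=O
Why: Ozonolysis with reductive work-up cleaves the terminal alkene to the aldehyde under neutral conditions, under which the C5 centre next to the new carbonyl (already in the more stable trans arrangement) should hold.

Step 7
Reactants: 9 (4R,5S)-4-[(2S)-butan-2-yl]-2,2-dimethyl-1,3-dioxane-5-carbaldehyde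
Product: 10 (4R,5S)-4-[(2S)-butan-2-yl]-5-[(E)-2-iodoethenyl]-2,2-dimethyl-1,3-dioxane
Conditions: CrCl2 (6 equiv), CHI3 (2 equiv), THF/1,4-dioxane, 0 °C to rt, dark
Reagents that add atoms: iodoform, IC(I)I
Why: Takai iodo-olefination: the geminal dichromium reagent formed from iodoform and divalent chromium adds to the aldehyde and eliminates to the E-alkenyl iodide under non-basic conditions that spare C5 and the acetonide.

Step 8
Reactants: 11 pent-4-en-1-ol
Product: 12 tert-butyldimethyl(pent-4-en-1-yloxy)silane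
Conditions: tBuMe2SiCl, imidazole, CH2Cl2, rt
Reagents that add atoms: tert-butyldimethylsilyl chloride, CC(C)(C)[Si](C)(C)Cl
Why: Silylation of a primary alcohol with a silyl chloride and imidazole is routine, and the bulky silyl ether keeps the oxygen from binding aluminium or zirconium in the next step.

Step 9
Reactants: 12 tert-butyldimethyl(pent-4-en-1-yloxy)silane, 13 trimethylaluminium, 10 (4R,5S)-4-[(2S)-butan-2-yl]-5-[(E)-2-iodoethenyl]-2,2-dimethyl-1,3-dioxane
Product: 16 tert-butyl{[(4R,6E)-7-[(4R,5S)-4-[(2S)-butan-2-yl]-2,2-dimethyl-1,3-dioxan-5-yl]-4-methylhept-6-en-1-yl]oxy}dimethylsilane, via alkylalane 14 (not isolated), via alkylzinc triflate 15 (not isolated)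
Conditions: 12 (2.5 equiv), Me3Al (5 equiv), (−)-bis(1-neomenthylindenyl)zirconium dichloride [(−)-(NMI)2ZrCl2, 5 mol%], methylaluminoxane (cat.), CH2Cl2, 0 °C to rt; volatiles removed in vacuo; Zn(OTf)2 (2.5 equiv), DMF, 70 °C; then 10 (1 equiv), Pd(DPEphos)Cl2 (5 mol%), iBu2AlH (10 mol%), DMF, rt
Reagents that add atoms: trimethylaluminium (compound 13), C[Al](C)C
Why: A chiral cationic methylzirconocene generated from (−)-(NMI)2ZrCl2 and Me3Al inserts the monosubstituted C8=C9 alkene of 12 with methyl delivered to C9 and the metal to C8, zirconium-to-aluminium exchange releases alkylalane 14 and turns the catalyst over, and Zn(OTf)2 in DMF then passes the 2-methylalkyl group to zinc (15), which enters a Negishi cycle (oxidative addition of 10 to zerovalent palladium made from Pd(DPEphos)Cl2 and iBu2AlH, transmetallation, reductive elimination) to form C7–C8. The closest known reaction type is the zirconium-catalysed asymmetric carboalumination of terminal alkenes bearing remote silyl ethers with one-pot palladium-catalysed alkenylation. No ring is closed. The new C9 centre (R) is set by enantioface selection under control of the neomenthylindenyl ligands alone, the (−)-catalyst being the series that gives (R)-2-methylalkylalanes, and because 10 is a single enantiomer any C9 epimer is a diastereomer that should be removable by chromatography. The step needs methyl delivery to the internal carbon (inherent to a monosubstituted alkene), preferential transfer of the 2-methylalkyl group over residual methyl groups (helped by stripping excess Me3Al and using the alane in excess over 10), retention of the E geometry (inherent to coupling at an alkenyl iodide) and suppression of β-hydride elimination (the wide bite angle of DPEphos). The acetonide and the silyl ether are inert to alkylaluminium and alkylzinc species under these conditions.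

Step 10
Reactants: 16 tert-butyl{[(4R,6E)-7-[(4R,5S)-4-[(2S)-butan-2-yl]-2,2-dimethyl-1,3-dioxan-5-yl]-4-methylhept-6-en-1-yl]oxy}dimethylsilane
Product: 17 (4R,6E)-7-[(4R,5S)-4-[(2S)-butan-2-yl]-2,2-dimethyl-1,3-dioxan-5-yl]-4-methylhept-6-en-1-ol
Conditions: Bu4NF, THF, 0 °C to rt
Reagents that add atoms: none
Why: Fluoride-mediated cleavage of a primary silyl ether leaves the acetonide, the alkene and all stereocentres untouched.

Step 11
Reactants: 17 (4R,6E)-7-[(4R,5S)-4-[(2S)-butan-2-yl]-2,2-dimethyl-1,3-dioxan-5-yl]-4-methylhept-6-en-1-ol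
Product: 19 (4R,6E)-7-[(4R,5S)-4-[(2S)-butan-2-yl]-2,2-dimethyl-1,3-dioxan-5-yl]-4-methylhept-6-enoic acid, via aldehyde 18 (not isolated)
Conditions: TEMPO (cat.), NaClO2, NaOCl (cat.), MeCN/phosphate buffer pH 6.7, 35 °C
Reagents that add atoms: sodium chlorite, [Na+].[O-]Cl=O
Why: Nitroxyl-catalysed oxidation of the primary alcohol to aldehyde 18 and chlorite oxidation of the aldehyde in one buffered medium give the C12 acid, the near-neutral pH sparing the acetonide and the low hypochlorite level sparing the alkene.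

Step 12
Reactants: 20 methyl (R)-3-hydroxybutanoate
Product: 21 tert-butyl (5R)-5-hydroxy-3-oxohexanoate
Conditions: tBuOAc (4 equiv), LiN(iPr)2 (4 equiv), THF, −78 to −30 °C; aqueous NH4Cl
Reagents that add atoms: tert-butyl acetate, CC(=O)OC(C)(C)C
Why: Crossed Claisen condensation of the methyl ester with excess lithium enolate of tert-butyl acetate (the first equivalent turns the hydroxyl into an inert alkoxide) gives the δ-hydroxy-β-keto ester without involving the C6' centre.

Step 13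
Reactants: 21 tert-butyl (5R)-5-hydroxy-3-oxohexanoate
Product: 23 (6R)-4-hydroxy-6-methyl-5,6-dihydro-2H-pyran-2-one, via hydroxy keto acid 22 (not isolated)
Conditions: CF3CO2H, CH2Cl2, 0 °C to rt
Reagents that add atoms: none
Why: Acidolysis of the tert-butyl ester followed by six-membered lactonisation of the δ-hydroxy-β-keto acid gives the pyran-2,4-dione in its enol form with C6' (R) unchanged.

Step 14
Reactants: 19 (4R,6E)-7-[(4R,5S)-4-[(2S)-butan-2-yl]-2,2-dimethyl-1,3-dioxan-5-yl]-4-methylhept-6-enoic acid, 23 (6R)-4-hydroxy-6-methyl-5,6-dihydro-2H-pyran-2-one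
Product: 25 (6R)-3-[(4R,6E)-7-[(4R,5S)-4-[(2S)-butan-2-yl]-2,2-dimethyl-1,3-dioxan-5-yl]-4-methylhept-6-enoyl]-4-hydroxy-6-methyl-5,6-dihydro-2H-pyran-2-one, via enol ester 24 (not isolated)
Conditions: DCC (1.2 equiv), DMAP (1.2 equiv), CH2Cl2, rt
Reagents that add atoms: none
Why: Carbodiimide-mediated O-acylation of the enol followed by DMAP-promoted O-to-C acyl migration (Fries-type rearrangement) places the acyl group on C3' and gives the chelated enolised tricarbonyl as the thermodynamic product without touching any stereocentre.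

Step 15
Reactants: 25 (6R)-3-[(4R,6E)-7-[(4R,5S)-4-[(2S)-butan-2-yl]-2,2-dimethyl-1,3-dioxan-5-yl]-4-methylhept-6-enoyl]-4-hydroxy-6-methyl-5,6-dihydro-2H-pyran-2-one
Product: 26 (6R)-4-hydroxy-3-[(4R,6E,8S,9R,10S)-9-hydroxy-8-(hydroxymethyl)-4,10-dimethyldodec-6-enoyl]-6-methyl-5,6-dihydro-2H-pyran-2-one
Conditions: AcOH/H2O/THF (3:1:1), 40 °C
Reagents that add atoms: none
Why: Hydrolysis of the acetonide in dilute aqueous acid frees the C4 and C13 hydroxyls, conditions to which the enolised acylpyranone and the alkene are stable.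

Step 16
Reactants: 26 (6R)-4-hydroxy-3-[(4R,6E,8S,9R,10S)-9-hydroxy-8-(hydroxymethyl)-4,10-dimethyldodec-6-enoyl]-6-methyl-5,6-dihydro-2H-pyran-2-one
Product: 28 (2R,3E,6R)-9-[(6R)-4-hydroxy-6-methyl-2-oxo-5,6-dihydro-2H-pyran-3-yl]-2-[(1R,2S)-1-hydroxy-2-methylbutyl]-6-methyl-9-oxonon-3-enoic acid, via hydroxy aldehyde 27 (not isolated)
Conditions: TEMPO (0.2 equiv), PhI(OAc)2 (2.5 equiv), MeCN/H2O (1:1), 0 °C to rt
Reagents that add atoms: water, O
Why: Nitroxyl-catalysed oxidation with a trivalent iodine co-oxidant is selective for the primary C13 alcohol over the hindered secondary C4 alcohol, and in aqueous medium the aldehyde hydrate is oxidised on to the acid without isolation of the epimerisable aldehyde 27, so C5 should keep its configuration.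

Compound list

1 | (S)-2-methylbutan-1-ol | CC[C@H](C)CO | starting material
2 | (S)-2-methylbutanal (formed in the flask) | CC[C@H](C)C=O | intermediate
3 | ethyl (2E,4S)-4-methylhex-2-enoate | CC[C@H](C)/C=C/C(=O)OCC | intermediate
4 | (2E,4S)-4-methylhex-2-en-1-ol | CC[C@H](C)/C=C/CO | intermediate
5 | [(2R,3R)-3-[(2S)-butan-2-yl]oxiran-2-yl]methanol | CC[C@H](C)[C@H]1O[C@@H]1CO | intermediate
6 | (2S,3R,4S)-2-ethenyl-4-methylhexane-1,3-diol | CC[C@H](C)[C@@H](O)[C@@H](C=C)CO | intermediate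
7 | (4R,5S)-4-[(2S)-butan-2-yl]-5-ethenyl-2,2-dimethyl-1,3-dioxane | CC[C@H](C)[C@H]1OC(C)(C)OC[C@@H]1C=C | intermediate
8 | 3-[(4R,5S)-4-[(2S)-butan-2-yl]-2,2-dimethyl-1,3-dioxan-5-yl]-1,2,4-trioxolane (ozonide, mixture at the trioxolane carbon, formed in the flask) | CC[C@H](C)[C@H]1OC(C)(C)OC[C@@H]1C1OCOO1 | intermediate
9 | (4R,5S)-4-[(2S)-butan-2-yl]-2,2-dimethyl-1,3-dioxane-5-carbaldehyde | CC[C@H](C)[C@H]1OC(C)(C)OC[C@@H]1C=O | intermediate
10 | (4R,5S)-4-[(2S)-butan-2-yl]-5-[(E)-2-iodoethenyl]-2,2-dimethyl-1,3-dioxane | CC[C@H](C)[C@H]1OC(C)(C)OC[C@@H]1/C=C/I | intermediate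
11 | pent-4-en-1-ol | C=CCCCO | starting material
12 | tert-butyldimethyl(pent-4-en-1-yloxy)silane | C=CCCCO[Si](C)(C)C(C)(C)C | intermediate
13 | trimethylaluminium | C[Al](C)C | starting material
14 | {(2R)-5-[(tert-butyldimethylsilyl)oxy]-2-methylpentyl}dimethylaluminium (formed in the flask) | C[Al](C)C[C@H](C)CCCO[Si](C)(C)C(C)(C)C | intermediate
15 | {(2R)-5-[(tert-butyldimethylsilyl)oxy]-2-methylpentyl}zinc trifluoromethanesulfonate (formed in the flask) | FC(F)(F)S(=O)(=O)O[Zn]C[C@H](C)CCCO[Si](C)(C)C(C)(C)C | intermediate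
16 | tert-butyl{[(4R,6E)-7-[(4R,5S)-4-[(2S)-butan-2-yl]-2,2-dimethyl-1,3-dioxan-5-yl]-4-methylhept-6-en-1-yl]oxy}dimethylsilane | CC[C@H](C)[C@H]1OC(C)(C)OC[C@@H]1/C=C/C[C@H](C)CCCO[Si](C)(C)C(C)(C)C | intermediate
17 | (4R,6E)-7-[(4R,5S)-4-[(2S)-butan-2-yl]-2,2-dimethyl-1,3-dioxan-5-yl]-4-methylhept-6-en-1-ol | CC[C@H](C)[C@H]1OC(C)(C)OC[C@@H]1/C=C/C[C@H](C)CCCO | intermediate
18 | (4R,6E)-7-[(4R,5S)-4-[(2S)-butan-2-yl]-2,2-dimethyl-1,3-dioxan-5-yl]-4-methylhept-6-enal (formed in the flask) | CC[C@H](C)[C@H]1OC(C)(C)OC[C@@H]1/C=C/C[C@H](C)CCC=O | intermediate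
19 | (4R,6E)-7-[(4R,5S)-4-[(2S)-butan-2-yl]-2,2-dimethyl-1,3-dioxan-5-yl]-4-methylhept-6-enoic acid | CC[C@H](C)[C@H]1OC(C)(C)OC[C@@H]1/C=C/C[C@H](C)CCC(=O)O | intermediate
20 | methyl (R)-3-hydroxybutanoate | C[C@@H](O)CC(=O)OC | starting material
21 | tert-butyl (5R)-5-hydroxy-3-oxohexanoate | C[C@@H](O)CC(=O)CC(=O)OC(C)(C)C | intermediate
22 | (5R)-5-hydroxy-3-oxohexanoic acid (formed in the flask) | C[C@@H](O)CC(=O)CC(=O)O | intermediate
23 | (6R)-4-hydroxy-6-methyl-5,6-dihydro-2H-pyran-2-one | C[C@@H]1CC(O)=CC(=O)O1 | intermediate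
24 | (6R)-6-methyl-2-oxo-5,6-dihydro-2H-pyran-4-yl (4R,6E)-7-[(4R,5S)-4-[(2S)-butan-2-yl]-2,2-dimethyl-1,3-dioxan-5-yl]-4-methylhept-6-enoate (formed in the flask) | CC[C@H](C)[C@H]1OC(C)(C)OC[C@@H]1/C=C/C[C@H](C)CCC(=O)OC1=CC(=O)O[C@H](C)C1 | intermediate
25 | (6R)-3-[(4R,6E)-7-[(4R,5S)-4-[(2S)-butan-2-yl]-2,2-dimethyl-1,3-dioxan-5-yl]-4-methylhept-6-enoyl]-4-hydroxy-6-methyl-5,6-dihydro-2H-pyran-2-one | CC[C@H](C)[C@H]1OC(C)(C)OC[C@@H]1/C=C/C[C@H](C)CCC(=O)C1=C(O)C[C@@H](C)OC1=O | intermediate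
26 | (6R)-4-hydroxy-3-[(4R,6E,8S,9R,10S)-9-hydroxy-8-(hydroxymethyl)-4,10-dimethyldodec-6-enoyl]-6-methyl-5,6-dihydro-2H-pyran-2-one | CC[C@H](C)[C@@H](O)[C@@H](/C=C/C[C@H](C)CCC(=O)C1=C(O)C[C@@H](C)OC1=O)CO | intermediate
27 | (2R,3E,6R)-9-[(6R)-4-hydroxy-6-methyl-2-oxo-5,6-dihydro-2H-pyran-3-yl]-2-[(1R,2S)-1-hydroxy-2-methylbutyl]-6-methyl-9-oxonon-3-enal (formed in the flask) | CC[C@H](C)[C@@H](O)[C@@H](/C=C/C[C@H](C)CCC(=O)C1=C(O)C[C@@H](C)OC1=O)C=O | intermediate
28 | (2R,3E,6R)-9-[(6R)-4-hydroxy-6-methyl-2-oxo-5,6-dihydro-2H-pyran-3-yl]-2-[(1R,2S)-1-hydroxy-2-methylbutyl]-6-methyl-9-oxonon-3-enoic acid | CC[C@H](C)[C@@H](O)[C@@H](/C=C/C[C@H](C)CCC(=O)C1=C(O)C[C@@H](C)OC1=O)C(=O)O | target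

Total step count: 16 steps.
Longest linear sequence: 13 steps (steps 1–7, 9–11, 14–16).

Steps most likely to fail

Step 9. What may go wrong: incomplete enantioface control at C9 together with poor chromatographic separation of the C9 epimers, competing transfer of methyl groups from the metal to the iodide, or β-hydride elimination of the alkylpalladium intermediate. The fallback uncouples the two operations and sets out from 12 and 13. The same carboalumination (via 14) is quenched with dry O2 to give (2R)-5-[(tert-butyldimethylsilyl)oxy]-2-methylpentan-1-ol F1. Its enantiomeric purity is raised by lipase-catalysed kinetic acetylation (Burkholderia cepacia lipase, vinyl acetate), which should acetylate the minor (S)-alcohol faster. Appel iodination (I2, PPh3, imidazole, CH2Cl2) gives tert-butyl{[(4R)-5-iodo-4-methylpentyl]oxy}dimethylsilane F2. Zinc insertion (Zn dust, LiCl, THF) gives [(2R)-5-[(tert-butyldimethylsilyl)oxy]-2-methylpentyl](iodo)zinc F3. Negishi coupling of F3 with 10 (Pd(DPEphos)Cl2 or Pd(PPh3)4, THF/DMF, rt) comes back to the route at 16.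

Step 16. What may go wrong: attack of the trivalent iodine oxidant or the oxoammonium species on the electron-rich enolised tricarbonyl, over-oxidation at C4, or epimerisation at C5 and migration of the C6=C7 alkene while the β-hydroxy aldehyde is present. The fallback closes the ring last, so that no acylpyranone is present during the oxidation, and sets out from 19. Condensation with Meldrum's acid (DCC, DMAP, CH2Cl2) gives 5-[(4R,6E)-7-[(4R,5S)-4-[(2S)-butan-2-yl]-2,2-dimethyl-1,3-dioxan-5-yl]-1-hydroxy-4-methylhept-6-en-1-ylidene]-2,2-dimethyl-1,3-dioxane-4,6-dione F4. Heating F4 with 20 in toluene (acylketene capture) gives (2R)-4-methoxy-4-oxobutan-2-yl (6R,8E)-9-[(4R,5S)-4-[(2S)-butan-2-yl]-2,2-dimethyl-1,3-dioxan-5-yl]-6-methyl-3-oxonon-8-enoate F5. Aqueous acetic acid removes the acetonide to give (2R)-4-methoxy-4-oxobutan-2-yl (6R,8E,10S,11R,12S)-11-hydroxy-10-(hydroxymethyl)-6,12-dimethyl-3-oxotetradec-8-enoate F6. TEMPO/PhI(OAc)2 in aqueous MeCN oxidises C13 through (2R)-4-methoxy-4-oxobutan-2-yl (6R,8E,10R,11R,12S)-10-formyl-11-hydroxy-6,12-dimethyl-3-oxotetradec-8-enoate F7 to (2R,3E,6R)-2-[(1R,2S)-1-hydroxy-2-methylbutyl]-11-{[(2R)-4-methoxy-4-oxobutan-2-yl]oxy}-6-methyl-9,11-dioxoundec-3-enoic acid F8. Dieckmann cyclisation of F8 (KOtBu, 3.3 equiv, THF/tBuOH, 0 °C, then acid) closes C3'–C4' and comes back to the route at 28.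

Step 7. What may go wrong: incomplete E-selectivity with a Z-iodide that is hard to remove, or β-elimination and epimerisation of the β-alkoxy aldehyde on the Lewis-acidic trivalent chromium salts. The fallback sets out from 9. Ohira–Bestmann homologation (dimethyl (1-diazo-2-oxopropyl)phosphonate, K2CO3, MeOH, 0 °C) gives (4R,5S)-4-[(2S)-butan-2-yl]-5-ethynyl-2,2-dimethyl-1,3-dioxane F9. Hydrozirconation with Cp2Zr(H)Cl (THF, rt) gives chlorobis(cyclopentadienyl)[(E)-2-[(4R,5S)-4-[(2S)-butan-2-yl]-2,2-dimethyl-1,3-dioxan-5-yl]ethenyl]zirconium F10. Iodinolysis of F10 (I2, 0 °C) comes back to the route at 10, the E geometry now following from syn addition of Zr–H across the alkyne.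

Further compounds

F1 | step 9 | (2R)-5-[(tert-butyldimethylsilyl)oxy]-2-methylpentan-1-ol | OC[C@H](C)CCCO[Si](C)(C)C(C)(C)C
F2 | step 9 | tert-butyl{[(4R)-5-iodo-4-methylpentyl]oxy}dimethylsilane | IC[C@H](C)CCCO[Si](C)(C)C(C)(C)C
F3 | step 9 | [(2R)-5-[(tert-butyldimethylsilyl)oxy]-2-methylpentyl](iodo)zinc | I[Zn]C[C@H](C)CCCO[Si](C)(C)C(C)(C)C
F4 | step 16 | 5-[(4R,6E)-7-[(4R,5S)-4-[(2S)-butan-2-yl]-2,2-dimethyl-1,3-dioxan-5-yl]-1-hydroxy-4-methylhept-6-en-1-ylidene]-2,2-dimethyl-1,3-dioxane-4,6-dione | CC[C@H](C)[C@H]1OC(C)(C)OC[C@@H]1/C=C/C[C@H](C)CCC(O)=C1C(=O)OC(C)(C)OC1=O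
F5 | step 16 | (2R)-4-methoxy-4-oxobutan-2-yl (6R,8E)-9-[(4R,5S)-4-[(2S)-butan-2-yl]-2,2-dimethyl-1,3-dioxan-5-yl]-6-methyl-3-oxonon-8-enoate | CC[C@H](C)[C@H]1OC(C)(C)OC[C@@H]1/C=C/C[C@H](C)CCC(=O)CC(=O)O[C@H](C)CC(=O)OC
F6 | step 16 | (2R)-4-methoxy-4-oxobutan-2-yl (6R,8E,10S,11R,12S)-11-hydroxy-10-(hydroxymethyl)-6,12-dimethyl-3-oxotetradec-8-enoate | CC[C@H](C)[C@@H](O)[C@@H](/C=C/C[C@H](C)CCC(=O)CC(=O)O[C@H](C)CC(=O)OC)CO
F7 | step 16 | (2R)-4-methoxy-4-oxobutan-2-yl (6R,8E,10R,11R,12S)-10-formyl-11-hydroxy-6,12-dimethyl-3-oxotetradec-8-enoate | CC[C@H](C)[C@@H](O)[C@@H](/C=C/C[C@H](C)CCC(=O)CC(=O)O[C@H](C)CC(=O)OC)C=O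
F8 | step 16 | (2R,3E,6R)-2-[(1R,2S)-1-hydroxy-2-methylbutyl]-11-{[(2R)-4-methoxy-4-oxobutan-2-yl]oxy}-6-methyl-9,11-dioxoundec-3-enoic acid | CC[C@H](C)[C@@H](O)[C@@H](/C=C/C[C@H](C)CCC(=O)CC(=O)O[C@H](C)CC(=O)OC)C(=O)O
F9 | step 7 | (4R,5S)-4-[(2S)-butan-2-yl]-5-ethynyl-2,2-dimethyl-1,3-dioxane | CC[C@H](C)[C@H]1OC(C)(C)OC[C@@H]1C#C
F10 | step 7 | chlorobis(cyclopentadienyl)[(E)-2-[(4R,5S)-4-[(2S)-butan-2-yl]-2,2-dimethyl-1,3-dioxan-5-yl]ethenyl]zirconium | CC[C@H](C)[C@H]1OC(C)(C)OC[C@@H]1/C=C/[Zr](Cl)(C1C=CC=C1)C1C=CC=C1
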